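**Retrosynthetic overview**

1. Ring numbering: C1 (C=O next to C–OH), C2 (OH), C3 (henicosyl), C4 (C=O), C5 (OMe), C6 (H). The last step frees the C2 hydroxyl from a tert-butyl ether of the quinone.
2. The quinone ring (the only ring) comes from a hydroquinone, which is closed at C4–C5 by 6π-electrocyclization of a dienylketene. The ketene is released by thermal 4π opening of a 4-hydroxy-4-[(Z)-2-methoxyvinyl]cyclobutenone; ring expansion from four to six members and oxidation are one operation.
3. Enabling feature: C1(=O)–C2(O)=C3(alkyl)–C4(=O) is a squaric-acid pattern (four contiguous carbons, three oxygenated, C1 and C4 para). With C1 bonded to C4 it is a cyclobutenone whose opening makes C4 a ketene carbon; the enol-ether double bond C5(OMe)=C6H is the 2π partner.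
4. The cyclobutenone comes from 3-tert-butoxy-4-henicosylcyclobutenedione and (Z)-2-methoxyvinyllithium; the dione comes from di-tert-butyl squarate and henicosylmagnesium bromide (from henicosan-1-ol).
5. Ring order: the four-membered ring is bought (squarate); the six-membered quinone ring is made from it in the key step.

Key step: step 5

Assumption: the side chain is read as the unbranched henicosyl (C21) chain; the target is achiral, and the single stereocentre of intermediates 4, 8, 9, 12, 13 and 15 is racemic and is destroyed before the end. Henicosan-1-ol, methoxyethene and di-tert-butyl squarate are taken as commercial.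

**Route**

Step 1
Reactants: 1 henicosan-1-ol
Product: 2 1-bromohenicosane
Conditions: CBr4, PPh3, CH2Cl2, 0 °C → rt
Reagents that add atoms: carbon tetrabromide, BrC(Br)(Br)Br
Why: Appel bromination, in which bromide displaces the alkoxyphosphonium ion by SN2 at the primary carbon, should be clean for a long unbranched alcohol.

Step 2
Reactants: 3 methoxyethene
Product: 5 (Z)-1-bromo-2-methoxyethene, via 1,2-dibromo-1-methoxyethane 4 (not isolated)
Conditions: Br2, pentane, −78 °C; then PhNEt2, 90 °C, distil
Reagents that add atoms: bromine, BrBr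
Why: Bromine addition to the enol ether followed by amine-mediated dehydrobromination of the α-bromo ether (addition–elimination) should give mainly the (Z)-isomer, as for the ethoxy analogue, and any (E)-isomer is harmless because its lithio derivative undergoes anti β-elimination in step 4.

Step 3
Reactants: 2 1-bromohenicosane; 6 di-tert-butyl squarate (3,4-di-tert-butoxycyclobut-3-ene-1,2-dione)
Product: 10 3-tert-butoxy-4-henicosylcyclobut-3-ene-1,2-dione, via henicosylmagnesium bromide 7 (not isolated), via bromomagnesium alkoxide adduct 8 (not isolated), via tertiary trifluoroacetate 9 (not isolated)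
Conditions: Mg, THF, 50 °C; then 6, THF, −78 → −20 °C; then (CF3CO)2O, −78 °C; cold aq NaHCO3
Reagents that add atoms: none
Why: Grignard 1,2-addition to one of the two equivalent squarate carbonyls, O-trifluoroacetylation and ionization with loss of a tert-butyl cation from the resulting oxocarbenium ion (the standard squarate addition/1,3-carbonyl transposition) should give the alkylcyclobutenedione with one tert-butoxy group kept.

Step 4
Reactants: 5 (Z)-1-bromo-2-methoxyethene; 10 3-tert-butoxy-4-henicosylcyclobut-3-ene-1,2-dione
Product: 13 racemic 3-tert-butoxy-2-henicosyl-4-hydroxy-4-[(Z)-2-methoxyethenyl]cyclobut-2-en-1-one, via (Z)-2-methoxyvinyllithium 11 (not isolated), via lithium alkoxide of the adduct 12 (not isolated)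
Conditions: n-BuLi, Et2O, −78 °C; then 10, THF, −78 → −40 °C; H2O quench at −78 °C; Et3N-deactivated silica
Reagents that add atoms: none
Why: Bromine–lithium exchange with retention of alkene geometry gives the chelation-stabilized (Z)-β-methoxyvinyllithium, which should add 1,2 to the ketone-like carbonyl next to the tert-butoxy-bearing carbon because the other carbonyl is deactivated as a vinylogous ester; the carbinol stereocentre forms racemic and is erased in step 5.

Step 5
Reactants: 13 racemic 3-tert-butoxy-2-henicosyl-4-hydroxy-4-[(Z)-2-methoxyethenyl]cyclobut-2-en-1-one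
Product: 17 2-tert-butoxy-3-henicosyl-5-methoxycyclohexa-2,5-diene-1,4-dione, via dienylketene 14 (not isolated), via cyclohexadienone 15 (not isolated), via hydroquinone 16 (not isolated)
Conditions: PhMe (degassed), 110 °C; then Ag2O, rt
Reagents that add atoms: none
Why: Heating should open the cyclobutenone by conrotatory 4π-electrocyclic cleavage of the bond between the carbonyl carbon and the carbinol carbon, the hydroxyl (donor) rotating outward so that the methoxyvinyl group turns inward, next to the ketene carbon of 14. The ketene carbon then bonds to the methoxy-bearing vinyl terminus in a thermally allowed disrotatory 6π-electrocyclization, which closes the six-membered carbocycle between the two ends of a 1,3,5-triene and forms the C4–C5 bond; cyclohexadienone 15 enolizes to the aromatic hydroquinone 16, and Ag2O removes two hydrogens to give the para-quinone. The closest known reaction type is the thermal ring expansion of squarate-derived 4-alkenyl- and 4-aryl-4-hydroxycyclobutenones to hydroquinones and quinones. The only new stereocentre is the methoxy-bearing carbon of 15, which forms racemic and vanishes on aromatization, so no stereocontrol is needed. The step needs torquoselectivity in the ring opening, secured by the outward preference of the hydroxyl group, and one regiochemical outcome, secured by the connectivity of 13: the henicosyl carbon is bonded to the future ketene carbon and the methoxy group sits on the distal vinyl carbon, so alkyl, protected hydroxyl and methoxy must arrive at C3, C2 and C5. The (Z)-enol ether puts only a small methoxy group inside the cyclization transition state, as an aryl group does in the 4-aryl cases, and the tert-butyl ether should survive neutral toluene at 110 °C.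

Step 6
Reactants: 17 2-tert-butoxy-3-henicosyl-5-methoxycyclohexa-2,5-diene-1,4-dione
Product: 18 3-henicosyl-2-hydroxy-5-methoxycyclohexa-2,5-diene-1,4-dione (target)
Conditions: CF3CO2H, CH2Cl2, 0 °C → rt
Reagents that add atoms: none
Why: Acidolysis of the tert-butyl vinylogous ester (loss of the tert-butyl cation as 2-methylpropene) should free the C2 hydroxyl, while the methyl vinylogous ester at C5 cannot ionize and stays.

**Compound list**

1 | henicosan-1-ol | CCCCCCCCCCCCCCCCCCCCCO | starting material
2 | 1-bromohenicosane | CCCCCCCCCCCCCCCCCCCCCBr | intermediate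
3 | methoxyethene | COC=C | starting material
4 | 1,2-dibromo-1-methoxyethane (racemic) | COC(Br)CBr | intermediate
5 | (Z)-1-bromo-2-methoxyethene | CO/C=C\Br | intermediate
6 | di-tert-butyl squarate (3,4-di-tert-butoxycyclobut-3-ene-1,2-dione) | CC(C)(C)OC1=C(OC(C)(C)C)C(=O)C1=O | starting material
7 | henicosylmagnesium bromide | CCCCCCCCCCCCCCCCCCCCC[Mg]Br | intermediate
8 | bromomagnesium 2,3-di-tert-butoxy-1-henicosyl-4-oxocyclobut-2-en-1-olate (racemic) | CCCCCCCCCCCCCCCCCCCCCC1(O[Mg]Br)C(OC(C)(C)C)=C(OC(C)(C)C)C1=O | intermediate
9 | 2,3-di-tert-butoxy-1-henicosyl-4-oxocyclobut-2-en-1-yl trifluoroacetate (racemic) | CCCCCCCCCCCCCCCCCCCCCC1(OC(=O)C(F)(F)F)C(OC(C)(C)C)=C(OC(C)(C)C)C1=O | intermediate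
10 | 3-tert-butoxy-4-henicosylcyclobut-3-ene-1,2-dione | CCCCCCCCCCCCCCCCCCCCCC1=C(OC(C)(C)C)C(=O)C1=O | intermediate
11 | (Z)-2-methoxyvinyllithium | [Li]/C=C\OC | intermediate
12 | lithium 2-tert-butoxy-3-henicosyl-1-[(Z)-2-methoxyethenyl]-4-oxocyclobut-2-en-1-olate (racemic) | CCCCCCCCCCCCCCCCCCCCCC1=C(OC(C)(C)C)C(O[Li])(/C=C\OC)C1=O | intermediate
13 | 3-tert-butoxy-2-henicosyl-4-hydroxy-4-[(Z)-2-methoxyethenyl]cyclobut-2-en-1-one (racemic) | CCCCCCCCCCCCCCCCCCCCCC1=C(OC(C)(C)C)C(O)(/C=C\OC)C1=O | intermediate
14 | (3Z,5Z)-3-tert-butoxy-2-henicosyl-4-hydroxy-6-methoxyhexa-1,3,5-trien-1-one | CCCCCCCCCCCCCCCCCCCCCC(=C=O)/C(OC(C)(C)C)=C(O)\C=C/OC | intermediate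
15 | 3-tert-butoxy-2-henicosyl-4-hydroxy-6-methoxycyclohexa-2,4-dien-1-one (racemic) | CCCCCCCCCCCCCCCCCCCCCC1=C(OC(C)(C)C)C(O)=CC(OC)C1=O | intermediate
16 | 2-tert-butoxy-3-henicosyl-5-methoxybenzene-1,4-diol | CCCCCCCCCCCCCCCCCCCCCc1c(O)c(OC)cc(O)c1OC(C)(C)C | intermediate
17 | 2-tert-butoxy-3-henicosyl-5-methoxycyclohexa-2,5-diene-1,4-dione | CCCCCCCCCCCCCCCCCCCCCC1=C(OC(C)(C)C)C(=O)C=C(OC)C1=O | intermediate
18 | 3-henicosyl-2-hydroxy-5-methoxycyclohexa-2,5-diene-1,4-dione | CCCCCCCCCCCCCCCCCCCCCC1=C(O)C(=O)C=C(OC)C1=O | target

**Step count**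

Total steps: 6. Longest linear sequence: 5 (steps 1, 3, 4, 5, 6); step 2 is a one-step side branch.

**Steps most likely to fail, with fallbacks**

Step 5 (key step). Risks: ring opening with inward rotation of the hydroxyl and capture of the ketene by it (lactonization to a furanone), early loss of the tert-butyl group, or over-oxidation of the electron-rich hydroquinone. The fallback sets out from 2 and comes back at 18, and builds the quinone from a ready-made arene. 1,2,4,5-Tetramethoxybenzene (COc1cc(OC)c(OC)cc1OC, commercial) is lithiated with n-BuLi in THF to 2,3,5,6-tetramethoxyphenyllithium F1. This is alkylated with 2 to give 3-henicosyl-1,2,4,5-tetramethoxybenzene F2. Oxidative demethylation with (NH4)2Ce(NO3)6 in MeCN/H2O should give 3-henicosyl-2,5-dimethoxycyclohexa-2,5-diene-1,4-dione F3. HClO4 in aqueous dioxane should then hydrolyse the methoxy group next to the alkyl chain, the more labile one in 3-alkyl-2,5-dimethoxybenzoquinones, to give 18.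

Step 4. Risks: β-elimination of LiOMe from the vinyllithium before it adds, addition at the wrong carbonyl, and acid-induced allylic transposition of the β-methoxyvinyl carbinol during isolation. The fallback sets out from 10 and comes back at 13; it brings in the two carbons as an acetylide and sets the (Z)-geometry by semihydrogenation. Lithium methoxyacetylide F4, made in the flask from 2-chloro-1,1-dimethoxyethane (COC(OC)CCl) and three equivalents of LiNEt2 in THF, is added to 10 at −78 °C. Aqueous quench gives 3-tert-butoxy-2-henicosyl-4-hydroxy-4-(methoxyethynyl)cyclobut-2-en-1-one F5. H2 over Pd/CaCO3 poisoned with Pb(OAc)2 and quinoline in EtOAc at rt should reduce the ynol ether to the (Z)-enol ether 13.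

Step 3. Risks: double addition of the Grignard reagent and loss of the second tert-butyl group under the acid released in the rearrangement. The fallback sets out from 2 (as its Grignard reagent 7) and comes back at 10; it forms the C–C bond in the robust isopropyl series and installs the tert-butyl group afterwards. Reagent 7 is added to diisopropyl squarate (CC(C)OC1=C(OC(C)C)C(=O)C1=O) and quenched with water to give 4-henicosyl-4-hydroxy-2,3-di(propan-2-yloxy)cyclobut-2-en-1-one F6. Catalytic HCl in CH2Cl2 rearranges this to 3-henicosyl-4-(propan-2-yloxy)cyclobut-3-ene-1,2-dione F7. Aqueous HCl in THF at reflux hydrolyses the vinylogous ester to 3-henicosyl-4-hydroxycyclobut-3-ene-1,2-dione F8. Ag2O converts this to silver 2-henicosyl-3,4-dioxocyclobut-1-en-1-olate F9, and tert-butyl chloride in Et2O should O-alkylate it to 10, the way di-tert-butyl squarate itself is made.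

**Further compounds**

F1 | step 5 | 2,3,5,6-tetramethoxyphenyllithium | [Li]c1c(OC)c(OC)cc(OC)c1OC
F2 | step 5 | 3-henicosyl-1,2,4,5-tetramethoxybenzene | CCCCCCCCCCCCCCCCCCCCCc1c(OC)c(OC)cc(OC)c1OC
F3 | step 5 | 3-henicosyl-2,5-dimethoxycyclohexa-2,5-diene-1,4-dione | CCCCCCCCCCCCCCCCCCCCCC1=C(OC)C(=O)C=C(OC)C1=O
F4 | step 4 | lithium methoxyacetylide | [Li]C#COC
F5 | step 4 | 3-tert-butoxy-2-henicosyl-4-hydroxy-4-(methoxyethynyl)cyclobut-2-en-1-one (racemic) | CCCCCCCCCCCCCCCCCCCCCC1=C(OC(C)(C)C)C(O)(C#COC)C1=O
F6 | step 3 | 4-henicosyl-4-hydroxy-2,3-di(propan-2-yloxy)cyclobut-2-en-1-one (racemic) | CCCCCCCCCCCCCCCCCCCCCC1(O)C(OC(C)C)=C(OC(C)C)C1=O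
F7 | step 3 | 3-henicosyl-4-(propan-2-yloxy)cyclobut-3-ene-1,2-dione | CCCCCCCCCCCCCCCCCCCCCC1=C(OC(C)C)C(=O)C1=O
F8 | step 3 | 3-henicosyl-4-hydroxycyclobut-3-ene-1,2-dione | CCCCCCCCCCCCCCCCCCCCCC1=C(O)C(=O)C1=O
F9 | step 3 | silver 2-henicosyl-3,4-dioxocyclobut-1-en-1-olate | CCCCCCCCCCCCCCCCCCCCCC1=C([O-])C(=O)C1=O.[Ag+]
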